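## Structural features

The target is a pentabrominated diaryl ether made of two benzene rings and nothing else: ring A carries OMe at C1, Br at C2 and C4 and the bridging oxygen at C6; ring B carries the bridging oxygen at C1', a free OH at C2' and three contiguous bromines at C4', C5' and C6'. The only link between the rings is the C6–O–C1' ether. Each ring is a catechol at heart, one oxygen of each pair being the bridge, so three kinds of oxygen (OMe, OH, shared ether) must be told apart. There is no stereocentre; the ether has three ortho substituents (C1–OMe, C2'–OH, C6'–Br) and is assumed to rotate freely, so the compound is treated as achiral. The fragile groups are the five aryl C–Br bonds (halogen–metal exchange, reduction, oxidative addition to low-valent metals), the free phenol, and the methyl ether that has to outlive the last unmasking. The real difficulty is the bridge: it joins two electron-poor rings at flanked carbons (C6 next to C1–OMe; C1' between C2'–OH and C6'–Br), and the two rings have different bromine patterns that a late bromination could not place independently. The key step uses the fact that on ring A the oxygen-bearing carbons C6 and C1 are neighbours and C1 has bromine at C2 on its other side: this is the 1,2-pattern a C1–C6 aryne accepts when the C2 bromine sends the nucleophile to C6 and the electrophile to C1.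

## Logic of the disconnections

**17 ⇒ 16.** The O–CH2 bond of the acetal on the C2' oxygen is cut. The free phenol of 17 would quench every carbanion on the way and would compete in the methylation, so it is carried masked. The gain is that the ring A oxygen at C1 and the ring B oxygen at C2' stay distinguishable to the end. The forward step must remove the acetal under acid mild enough to spare the methyl ether, the diaryl ether and five C–Br bonds.

**16 ⇒ 15.** The O–CH3 bond at C1 is cut. With the C2' oxygen masked, 15 has a single free hydroxyl, so methylation needs no selectivity. The demand is only that a hindered, acidic phenoxide reacts with a small electrophile.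

**15 ⇒ 12 (through 13 and 14).** The C1–O bond is traded for C1–I. Iodine is the one halogen that can be singled out among five bromines by halogen–magnesium exchange. The gain is that the C1 oxygen need not be present during the ether-forming step. The forward step must exchange iodine only, and the ortho-bromoarylmagnesium 13 must last until it is borylated to 14.

**12 ⇒ 4 + 8 (through 9, 10 and 11).** The O–C6 and C1–I bonds are cut together. Both are ortho bonds that an aryne forms in one operation, and an aryne is electrophilic enough to accept a hindered, electron-poor phenoxide. The molecule falls into two monocyclic halves, each already carrying its final bromine pattern. The forward step needs regioselective addition (oxygen to C6, not C1) and iodine capture by 11 faster than protonation or loss of bromide.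

**4 ⇒ 1 (through 2 and 3).** The C6–Si and O–S bonds are cut. An ortho-silylaryl triflate comes from an ortho-bromophenol by O-silylation, exchange and O→C silyl shift. In 1 the two ortho bromines are equivalent, and the two bromines left over are exactly those of ring A. The gain is one flask from a commodity phenol. The demand is exchange at an ortho and not the para bromine, with one equivalent of organolithium.

**8 ⇒ 7.** The C6'–Br bond (the bromine next to the future bridging oxygen) is cut. The free hydroxyl of 7 has its para position blocked and only one ortho position open, so it should direct the incoming bromine there and complete the contiguous tribromide. The demand is bromination ortho to OH rather than ortho to the acetal oxygen, in an acid-free medium.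

**7 ⇒ 5 (through 6).** The O–CH2 bond of the acetal is cut. Since 5 has a mirror plane, its two hydroxyls are identical and mono-protection raises no regiochemical question; the following bromination then decides which oxygen ends up next to bromine. This avoids having to distinguish the two hydroxyls of a tribrominated catechol, which differ only slightly in acidity. The demand is mono- over bis-alkylation.

## Other disconnections considered

**Alternative 1:** Ring B is cut at C3'–C4' and C1'–C6'. This leaves C1'–C2'–C3' as the ketone 1-(3,5-dibromo-2-methoxyphenoxy)propan-2-one A2, made from 3,5-dibromo-2-methoxyphenol A1 by O-alkylation with a haloacetone, and C4'–C5'–C6' as sodium nitromalonaldehyde A3. In the forward direction a double aldol-type condensation at both α-carbons of A2 with A3 in aqueous base, then dehydration and tautomerisation, should close ring B as 2-(3,5-dibromo-2-methoxyphenoxy)-4-nitrophenol A4.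

- In favour: the ring B hydroxyl is born from the ketone carbonyl and the ether oxygen already sits on the α-carbon, so the two ring B oxygens are distinguished by construction without a protecting group. On this point the alternative is better than the chosen plan. It also needs no aryne and no organometallic step, and the bridge is made by alkylating an unhindered phenol.
- Against: A4 has nitrogen where bromine is needed and no bromine on ring B at all. C4'–Br, C5'–Br and C6'–Br would all have to follow: nitro reduction beside two aryl bromides, dibromination at both positions ortho to the amine while C3' (ortho to OH) stays free, and a Sandmeyer bromination. A 4-aminophenol is prone to oxidation to a quinone imine and its diazonium salt to collapse to a diazo-oxide, so the phenol would need masking and release. A3 is a shock-sensitive salt.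
- Comparison: structurally this builds the carbocycle but postpones the whole halogen pattern, whereas the chosen plan brings each ring with its bromines in place. Mechanistically the condensation is more predictable than trapping a short-lived ortho-bromoaryl anion, but the three late substitutions are less so. In step count it should be clearly longer (about nine or ten steps in line against six).

**Alternative 2:** Ring B is cut at C1'–C2' and C5'–C6' into a four-carbon diene, 3-acetoxy-5-bromo-2H-pyran-2-one A5 (C2' to C5'), and a two-carbon alkyne, [(3,5-dibromo-2-methoxyphenoxy)ethynyl]trimethylsilane A6 (C1' and C6'), the ynol ether of A1. In the forward direction a thermal Diels–Alder addition of A6 across C3 and C6 of A5, with the oxygen-bearing alkyne carbon joining the acetoxy-bearing carbon, followed by decarboxylative retro-[4+2] fragmentation, should give 5-bromo-2-(3,5-dibromo-2-methoxyphenoxy)-3-(trimethylsilyl)phenyl acetate A7.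

- In favour: the ring B oxygens are differentiated from the start (acetate against aryl ether), and silicon marks C6' for ipso-bromination. On oxygen differentiation and on the placing of C4'–Br and C6'–Br it is the equal of, or better than, the chosen plan. Aromatisation is irreversible.
- Against: A7 still lacks C5'–Br. That bromine would have to enter para to the liberated hydroxyl at a carbon flanked by two substituents, in competition with the open ortho position C3'. A6 is normally reached by strongly basic elimination and metalation, which the two aryl bromides of ring A would not be expected to tolerate. A5 needs its own multi-step synthesis. The regiochemistry depends on matching a push–pull alkyne with a pyrone carrying both a donor and a halogen, which is less secure than one ortho bromine steering an aryne.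
- Comparison: three steps would follow the key step (deacetylation, bromodesilylation, bromination), the same number as in the chosen plan, but more precede it, so the route is longer overall.

**Alternative 3:** Ring A is traced back to a saturated ring. The C2–Br and C4–Br bonds are cut and the arene is lowered to the cyclohexanone 2-[6-(benzyloxy)-2,3,4-tribromophenoxy]cyclohexan-1-one A9, made from 6-(benzyloxy)-2,3,4-tribromophenol A8 by O-alkylation with an α-halocyclohexanone. In the forward direction an excess of brominating agent should α-brominate and dehydrobrominate repeatedly until the ring is a phenol, then brominate it ortho and para to the new hydroxyl, giving 2-[6-(benzyloxy)-2,3,4-tribromophenoxy]-4,6-dibromophenol A10.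

- In favour: the C1 oxygen arrives as the ketone, so no iodine has to be turned into oxygen. Only O-methylation and debenzylation would remain after the key step, one step fewer than in the chosen plan, and the total count is equal or lower; on step economy the alternative is the better. Ortho/para direction by OH gives exactly the 2,4-pattern, equal in regiochemical outcome. The bridge is made by plain alkylation.
- Against: several oxidation-level changes occur in one pot with little control. Bromination at the carbon bearing the aryloxy group gives an α-bromo ether from which the ring B phenoxide can be expelled, so the new bridge itself is at risk. Several equivalents of hydrogen halide are released beside a benzyl ether, and the benzyl ring is itself open to bromination. Hydrogenolytic debenzylation is ruled out by five C–Br bonds, and Lewis-acid debenzylation would compete with cleavage of the hindered methyl ether. A8 poses the same oxygen-differentiation problem as 8 (equal).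
- Comparison: structurally both plans join two pre-formed rings. Mechanistically the chosen plan confines its risk to one defined addition on a ring that already has its bromines, and ends with a mild acid unmasking. The alternative is shorter but less controlled.

Key step: step 4

## Route

Step 1
Reactants: 1 2,4,6-tribromophenol
Product: 4 2,4-dibromo-6-(trimethylsilyl)phenyl trifluoromethanesulfonate, via (2,4,6-tribromophenoxy)trimethylsilane 2 (not isolated), via lithium 2,4-dibromo-6-(trimethylsilyl)phenoxide 3 (not isolated)
Conditions: HMDS (0.6 equiv), THF, reflux, then evaporate; n-BuLi (1.0 equiv), THF, −78 → −40 °C; Tf2O (1.1 equiv), −78 °C → rt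
Reagents that add atoms: hexamethyldisilazane, C[Si](C)(C)N[Si](C)(C)C; trifluoromethanesulfonic anhydride, O=S(=O)(OS(=O)(=O)C(F)(F)F)C(F)(F)F
Why: O-silylation, bromine–lithium exchange at one of the two equivalent ortho positions and 1,3 O→C silyl migration (retro-Brook rearrangement) should give 3, which Tf2O traps at oxygen; the silyl shift drains only the ortho-lithiated species, so any para exchange can funnel back by intermolecular exchange. The lithiated carbon has no ortho bromine, so no aryne can form at this stage.

Step 2
Reactants: 5 4,5-dibromobenzene-1,2-diol
Product: 7 4,5-dibromo-2-(methoxymethoxy)phenol, via sodium 4,5-dibromo-2-hydroxyphenoxide 6 (not isolated)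
Conditions: NaH (1.0 equiv), THF/DMF, 0 °C; MOMCl (0.95 equiv), 0 °C → rt; aq NH4Cl
Reagents that add atoms: chloromethyl methyl ether (MOMCl), COCCl
Why: Williamson-type O-alkylation of the hydrogen-bonded monoanion 6; the two hydroxyls of 5 are identical by symmetry, so there is no regiochemical question. The mono-ether should be a weaker acid than 5, so the remaining monoanion is a poor base for it, which limits bis-alkylation; unreacted 5 is recovered.

Step 3
Reactants: 7 4,5-dibromo-2-(methoxymethoxy)phenol
Product: 8 2,3,4-tribromo-6-(methoxymethoxy)phenol
Conditions: NBS (1.05 equiv), i-Pr2NH (10 mol %), CH2Cl2, 0 °C → rt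
Reagents that add atoms: N-bromosuccinimide, O=C1CCC(=O)N1Br
Why: Electrophilic aromatic bromination (amine-catalysed ortho-bromination of a phenol with NBS); the free hydroxyl is a far stronger activator than the acetal oxygen and its para position is blocked, so bromine should enter at the single open ortho position. The acid-free medium spares the acetal.

Step 4
Reactants: 4 2,4-dibromo-6-(trimethylsilyl)phenyl trifluoromethanesulfonate; 8 2,3,4-tribromo-6-(methoxymethoxy)phenol
Product: 12 1,2,3-tribromo-4-(3,5-dibromo-2-iodophenoxy)-5-(methoxymethoxy)benzene, via potassium 2,3,4-tribromo-6-(methoxymethoxy)phenoxide 9 (not isolated), via 3,5-dibromobenzyne 10 (not isolated), via 2,4-dibromo-6-[2,3,4-tribromo-6-(methoxymethoxy)phenoxy]phenylpotassium 11 (not isolated)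
Conditions: 8 (1.3 equiv), KH (1.3 equiv), THF, 0 °C; then 18-crown-6 (2 equiv), KF (2 equiv), C4F9I (3 equiv), 4 (1.0 equiv) added slowly, THF, −10 °C → rt, dark
Reagents that add atoms: nonafluoro-1-iodobutane, FC(F)(F)C(F)(F)C(F)(F)C(F)(F)I
Why: Fluoride attacks silicon in 4 and triflate leaves, releasing aryne 10. The C–Br bond next to the triple bond distorts it so that the distal carbon (C6 of ring A) is the more electrophilic terminus; phenoxide 9 should add there, which puts the developing carbanion at C1, ortho to the inductively stabilising bromine, and keeps the bulky nucleophile away from that bromine. Aryl anion 11 then takes iodine from the perfluoroalkyl iodide through a halogen-bonded ate complex, forming O–C6 and C1–I; the perfluorobutyl anion collapses to the fluoroalkene and fluoride, so fluoride is returned. The closest known reaction type is the fluoride-triggered three-component coupling of ortho-silylaryl triflates with a heteroatom nucleophile and a halogen electrophile, phenoxides being among its less used nucleophiles. No ring is closed and no stereocentre is formed. Regioselectivity rests on the C2 bromine; the remote C4 bromine pulls weakly the other way, but ortho control and sterics should dominate. Iodine capture ahead of protonation or bromide loss is served by the proton-free medium (phenol fully deprotonated by KH, THF and not acetonitrile), the excess of iodine donor present from the start, slow aryne release and low temperature. The acetal is inert to fluoride, and the single iodine marks C1 alone for conversion into the methoxy carbon.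

Step 5
Reactants: 12 1,2,3-tribromo-4-(3,5-dibromo-2-iodophenoxy)-5-(methoxymethoxy)benzene
Product: 15 2,4-dibromo-6-[2,3,4-tribromo-6-(methoxymethoxy)phenoxy]phenol, via arylmagnesium chloride 13 (not isolated), via dimethyl arylboronate 14 (not isolated)
Conditions: i-PrMgCl·LiCl (1.05 equiv), THF, −78 °C; B(OMe)3 (2 equiv), −78 → 0 °C; 30% H2O2, aq NaOH, 0 °C → rt; aq Na2S2O3, dilute HCl
Reagents that add atoms: hydrogen peroxide, OO
Why: Iodine–magnesium exchange is far faster than bromine–magnesium exchange, so at −78 °C only C1–I should react; the ortho-bromoarylmagnesium 13 does not lose magnesium halide at this temperature and is trapped as 14. Alkaline peroxide then moves the aryl group from boron to oxygen (borylation–oxidation of an aryl Grignard reagent).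

Step 6
Reactants: 15 2,4-dibromo-6-[2,3,4-tribromo-6-(methoxymethoxy)phenoxy]phenol
Product: 16 1,2,3-tribromo-4-(3,5-dibromo-2-methoxyphenoxy)-5-(methoxymethoxy)benzene
Conditions: MeI (2 equiv), K2CO3 (2 equiv), DMF, rt
Reagents that add atoms: iodomethane, CI
Why: Williamson O-methylation; 15 has one free hydroxyl, which is acidic, and the electrophile is small enough for the flanked phenoxide.

Step 7
Reactants: 16 1,2,3-tribromo-4-(3,5-dibromo-2-methoxyphenoxy)-5-(methoxymethoxy)benzene
Product: 17 3,4,5-tribromo-2-(3,5-dibromo-2-methoxyphenoxy)phenol
Conditions: 3 M aq HCl, MeOH/THF, 50 °C
Reagents that add atoms: none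
Why: Acid-catalysed acetal cleavage with transfer of the methoxymethyl unit to methanol; the aryl methyl ether, the diaryl ether and the C–Br bonds are inert to dilute HCl.

## Compound list

1 | 2,4,6-tribromophenol | Oc1c(Br)cc(Br)cc1Br | starting material
2 | (2,4,6-tribromophenoxy)trimethylsilane | C[Si](C)(C)Oc1c(Br)cc(Br)cc1Br | intermediate
3 | lithium 2,4-dibromo-6-(trimethylsilyl)phenoxide | [Li+].C[Si](C)(C)c1cc(Br)cc(Br)c1[O-] | intermediate
4 | 2,4-dibromo-6-(trimethylsilyl)phenyl trifluoromethanesulfonate | C[Si](C)(C)c1cc(Br)cc(Br)c1OS(=O)(=O)C(F)(F)F | intermediate
5 | 4,5-dibromobenzene-1,2-diol | Oc1cc(Br)c(Br)cc1O | starting material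
6 | sodium 4,5-dibromo-2-hydroxyphenoxide | [Na+].[O-]c1cc(Br)c(Br)cc1O | intermediate
7 | 4,5-dibromo-2-(methoxymethoxy)phenol | COCOc1cc(Br)c(Br)cc1O | intermediate
8 | 2,3,4-tribromo-6-(methoxymethoxy)phenol | COCOc1cc(Br)c(Br)c(Br)c1O | intermediate
9 | potassium 2,3,4-tribromo-6-(methoxymethoxy)phenoxide | [K+].COCOc1cc(Br)c(Br)c(Br)c1[O-] | intermediate
10 | 3,5-dibromobenzyne | BrC1=CC(Br)=CC#C1 | intermediate
11 | 2,4-dibromo-6-[2,3,4-tribromo-6-(methoxymethoxy)phenoxy]phenylpotassium | [K+].COCOc1cc(Br)c(Br)c(Br)c1Oc1cc(Br)cc(Br)[c-]1 | intermediate
12 | 1,2,3-tribromo-4-(3,5-dibromo-2-iodophenoxy)-5-(methoxymethoxy)benzene | COCOc1cc(Br)c(Br)c(Br)c1Oc1cc(Br)cc(Br)c1I | intermediate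
13 | {2,4-dibromo-6-[2,3,4-tribromo-6-(methoxymethoxy)phenoxy]phenyl}magnesium chloride | COCOc1cc(Br)c(Br)c(Br)c1Oc1cc(Br)cc(Br)c1[Mg]Cl | intermediate
14 | dimethyl {2,4-dibromo-6-[2,3,4-tribromo-6-(methoxymethoxy)phenoxy]phenyl}boronate | COCOc1cc(Br)c(Br)c(Br)c1Oc1cc(Br)cc(Br)c1B(OC)OC | intermediate
15 | 2,4-dibromo-6-[2,3,4-tribromo-6-(methoxymethoxy)phenoxy]phenol | COCOc1cc(Br)c(Br)c(Br)c1Oc1cc(Br)cc(Br)c1O | intermediate
16 | 1,2,3-tribromo-4-(3,5-dibromo-2-methoxyphenoxy)-5-(methoxymethoxy)benzene | COCOc1cc(Br)c(Br)c(Br)c1Oc1cc(Br)cc(Br)c1OC | intermediate
17 | 3,4,5-tribromo-2-(3,5-dibromo-2-methoxyphenoxy)phenol | COc1c(Br)cc(Br)cc1Oc1c(O)cc(Br)c(Br)c1Br | target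

## Step count and least certain steps

Total: 7 steps. Longest linear sequence: 6 steps (5 → 7 → 8 → 12 → 15 → 16 → 17, steps 2 to 7); the ring A branch (1 → 4) is one step.

**Step 4 (key step).** The most likely failure is loss of bromide from the ortho-bromoaryl anion, or its protonation, before iodine transfer, because both are fast and need no second partner; the anion would then give a second aryne or the iodine-free ether. A second weakness is slow addition of the hindered, electron-poor phenoxide, which would let fluoride or the fluoroalkene by-product divert material. Fallback, setting out from 8: nucleophilic aromatic substitution on purchasable 2,4-dibromo-6-fluorobenzaldehyde (K2CO3, DMF, 80 °C), in which fluoride ortho to the formyl group should be displaced in preference to the bromides, would give 2,4-dibromo-6-[2,3,4-tribromo-6-(methoxymethoxy)phenoxy]benzaldehyde F1. Baeyer–Villiger oxidation with mCPBA in CH2Cl2, followed in the same flask by K2CO3/MeOH, would turn the formyl carbon into the C1 hydroxyl and come back to the route at 15, bypassing steps 4 and 5.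

**Step 5.** The likely failure is competing bromine–magnesium exchange on the tribrominated ring B, or elimination of magnesium halide from the ortho-bromoarylmagnesium if it warms before the borate captures it. Fallback, setting out from 12: copper-catalysed Ullmann-type methoxylation (CuI, 3,4,7,8-tetramethyl-1,10-phenanthroline, Cs2CO3, MeOH, toluene, 80 °C), which relies on monovalent copper inserting into C–I faster than into C–Br, would lead directly to 16 with no new intermediate and no organomagnesium species, skipping step 6.

**Step 1.** The likely failure is exchange at the para bromine or a second exchange, and incomplete O→C silyl shift, which would give mixtures of silylated phenols. Fallback, setting out from 1 by way of 2: bromine–magnesium exchange with i-PrMgCl·LiCl at −20 °C (favoured ortho to oxygen and tolerant of the remaining bromides), intermolecular C-silylation with Me3SiCl and O-desilylation on work-up would give 2,4-dibromo-6-(trimethylsilyl)phenol F2. This is purified and triflated (Tf2O, pyridine, CH2Cl2) to come back at 4. Silicon is delivered from outside rather than by migration, and the silylphenol is checked before the triflate is made.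

**Step 3.** The likely failure is bromination ortho to the acetal oxygen, loss of the acetal if HBr builds up, or oxidation of the electron-rich catechol mono-ether. Fallback, setting out from 5: the order is reversed. Bromination of the free diol (Br2, AcOH), whose two open positions are equivalent, would give 3,4,5-tribromobenzene-1,2-diol F3, which is acid-stable. Treatment with two equivalents of NaH and one of MOMCl in DMF should then place the acetal on the oxygen that is not flanked by bromine (less hindered and slightly more basic), coming back at 8. This selectivity is weaker than that of the main route, which is why it is the fallback.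

## Further compounds

F1 | step 4 | 2,4-dibromo-6-[2,3,4-tribromo-6-(methoxymethoxy)phenoxy]benzaldehyde | COCOc1cc(Br)c(Br)c(Br)c1Oc1cc(Br)cc(Br)c1C=O
F0 | step 5 | none | none
F2 | step 1 | 2,4-dibromo-6-(trimethylsilyl)phenol | C[Si](C)(C)c1cc(Br)cc(Br)c1O
F3 | step 3 | 3,4,5-tribromobenzene-1,2-diol | Oc1cc(Br)c(Br)c(Br)c1O
A1 | alternative 1 | 3,5-dibromo-2-methoxyphenol | COc1c(Br)cc(Br)cc1O
A2 | alternative 1 | 1-(3,5-dibromo-2-methoxyphenoxy)propan-2-one | COc1c(Br)cc(Br)cc1OCC(C)=O
A3 | alternative 1 | sodium nitromalonaldehyde | [Na+].O=C[C-](C=O)[N+](=O)[O-]
A4 | alternative 1 | 2-(3,5-dibromo-2-methoxyphenoxy)-4-nitrophenol | COc1c(Br)cc(Br)cc1Oc1cc([N+](=O)[O-])ccc1O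
A5 | alternative 2 | 3-acetoxy-5-bromo-2H-pyran-2-one | CC(=O)OC1=CC(Br)=COC1=O
A6 | alternative 2 | [(3,5-dibromo-2-methoxyphenoxy)ethynyl]trimethylsilane | COc1c(Br)cc(Br)cc1OC#C[Si](C)(C)C
A7 | alternative 2 | 5-bromo-2-(3,5-dibromo-2-methoxyphenoxy)-3-(trimethylsilyl)phenyl acetate | COc1c(Br)cc(Br)cc1Oc1c(OC(C)=O)cc(Br)cc1[Si](C)(C)C
A8 | alternative 3 | 6-(benzyloxy)-2,3,4-tribromophenol | Oc1c(OCc2ccccc2)cc(Br)c(Br)c1Br
A9 | alternative 3 | 2-[6-(benzyloxy)-2,3,4-tribromophenoxy]cyclohexan-1-one | O=C1CCCCC1Oc1c(OCc2ccccc2)cc(Br)c(Br)c1Br
A10 | alternative 3 | 2-[6-(benzyloxy)-2,3,4-tribromophenoxy]-4,6-dibromophenol | Oc1c(Br)cc(Br)cc1Oc1c(OCc2ccccc2)cc(Br)c(Br)c1Br
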